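Slowness was what these runs showed best: after 30.0 min the north-east run still read 80% of its substrate and the north run 76%.

| flask | substrate | partner | free catalyst | remark | time |
|---|---|---|---|---|---|
| north-east | 0.25 M | 0.34 M (fed, over 6.0 min) | 5 mM | run made earlier |  |
| north | 0.25 M | 0.75 M (fed, over 6.0 min) | 5 mM | run made earlier |  |
| north-west | 0.25 M | 0.50 M (fed, over 6.0 min) | 10 mM | run made earlier |  |
| flask | 0.25 M | 0.500 M (fed, over 6.0 min) | 5.0 mM |  | 40 min |

- north-east (time / min: substrate / %, target / %): 2.50: 98, 2; 5.00: 96, 2; 10.0: 95, 4; 15.0: 92, 10; 30.0: 80, 15
- north (time / min: substrate / %, target / %): 2.50: 98, 0; 5.00: 93, 2; 10.0: 90, 6; 15.0: 90, 8; 30.0: 76, 24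
- north-west (time / min: substrate / %, target / %): 3.00: 96, 1; 8.00: 91, 11; 15.0: 80, 18; 25.0: 68, 32; 30.0: 66, 33

(readings scatter by 1.5 percentage points)

- by-product is meant together with its idle adduct
- steps that have been proposed: substrate + free catalyst <-> catalyst intermediate A; partner + catalyst intermediate A -> catalyst intermediate B; partner + by-product <-> idle adduct; catalyst intermediate B -> by-product + catalyst intermediate C; catalyst intermediate C <-> free catalyst + target
- the earlier runs do not show how much of partner is bound; that part of a forecast is a guess

* part of the substrate that has reacted at 40 min
* share of the unused partner that is free and not bound as idle adduct, at 40 min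

I folded the flask into one number. Its partner charge of 0.500 M sits at the geometric mean of the north-east and north charges, and both runs had the flask's catalyst. So I averaged their logarithms of substrate charged over substrate left and stretched that from 30.0 min to 40 min, which gave 0.332. This clock number, the natural logarithm of substrate charged over substrate left, taken as growing in step with catalyst and time, treats the substrate as pseudo-first-order and puts the reacted part at 28.2%.

Was one number enough? The north-west run, scaled from 10 mM of catalyst to 5.0 mM, gives 0.277, or 24.2% reacted. That is a gap of 4 percentage points with readings scattering by 1.5 points, so I kept the figure from the flask's own catalyst. Binding every by-product leaves 83.6% of the unused partner free; how much really binds was a guess.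

The forecast said 25% reacted, on the ground that “Curves are nearly linear after the feed, with little visible slowing”, and 92% free, its words there being “I guess moderate binding”. My reacted part stood higher.

The flask gave 27.1% reacted and 96.1% free.

    substrate + free catalyst ⇌ catalyst intermediate A (K = 7.20 M⁻¹, k = 0.0868 M⁻¹ s⁻¹)
    partner + catalyst intermediate A → catalyst intermediate B (k = 0.0615 M⁻¹ s⁻¹)
    partner + by-product ⇌ idle adduct, settled at all times (K = 0.830 M⁻¹)
    catalyst intermediate B → by-product + catalyst intermediate C (k = 0.0213 s⁻¹)
    catalyst intermediate C ⇌ free catalyst + target (K = 0.530 M, k = 0.134 s⁻¹)

Read back, the flask's clock number was 0.316 against my 0.332. Scaled to a neighbouring flask with 0.013 M of free catalyst, it gives 0.862, or 57.8% reacted, and that flask gave 57.1%. With 6.10 mM of free catalyst, the reacted part of this flask moved by 5 points. In the flask, partner's half-life by its step with catalyst intermediate A was 190 min, long against the 40 min of the run. At the end, 83% of the partner charged still stood unbound.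

All runs are calculated for an exercise; noise was put on by code.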